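The nine-membered oxacycle (ether O, C4, C5, C6, C7, C8, C9, C10, C1) is disconnected at C7–C8. The butenolide is carried as a 3-bromofuran, and an extra oxygen on C5 lies 1,4 to C7 across the C6=C7 edge of that ring. The acyl carbon C8 is therefore first tied to O5 in an eight-membered lactone and then moved from oxygen to carbon. In one operation bromine–lithium exchange forms C7–C8, enlarges the eight-membered ring to the nine-membered one and frees O5, which later departs to create C5=C6. The precursor is a tetrahydrofuran-bridged bromofuryl lactone built from (R)-linalool and 3,4-dibromofuran.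

Key step: step 10

Remark on numbering (germacrane numbering):
- Tetrahydrofuran ring: C1 = OCH next to C10, C2 and C3 = its CH2 groups, C4 = C(CH3)(O).
- Alkene and lactone: C5 = alkene CH, C6 = enol-lactone carbon, C7 = alkene carbon bearing C8, C11 = lactone α-carbon, C12 = lactone C=O, C13 = CH2OAc.
- Remaining ring carbons: C8 = CH–O–methacryloyl, C9 = CH2, C10 = C(CH3)(OH).
- The target is (1S,4R,5E,8S,10R).

Assumption: (R)-(−)-linalool is used in enantiomerically pure form. Its carbinol carbon becomes C4.

Step 1
Reactants: 1 (R)-(−)-linalool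
Product: 3 cis-linalool oxide 2-[(2S,5R)-5-methyl-5-vinyltetrahydrofuran-2-yl]propan-2-ol, via epoxylinalool 2 (not isolated)
Conditions: D-fructose-derived Shi ketone (D-Epoxone, 30 mol%), KHSO5 (as 2KHSO5·KHSO4·K2SO4), K2CO3, MeCN/dimethoxymethane/H2O, pH 10.5, 0 °C; then camphorsulfonic acid (cat.), CH2Cl2, 0 °C
Reagents that add atoms: potassium peroxymonosulfate KHSO5, [K+].[O-]S(=O)(=O)OO
Why: Shi epoxidation should oxidise only the electron-rich trisubstituted alkene from the face that gives the (6R)-epoxide 2, and the tertiary alcohol then opens it 5-exo-tet with inversion, so that C1 becomes (S) and C10 stands cis to the vinyl group on C4.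

Step 2
Reactants: 3 cis-linalool oxide
Product: 4 (2R,5S)-2-methyl-5-(prop-1-en-2-yl)-2-vinyltetrahydrofuran
Conditions: SOCl2, pyridine, CH2Cl2, −10 to 0 °C
Reagents that add atoms: none
Why: In this E2-type dehydration of a tertiary alcohol, loss of one of six methyl hydrogens is favoured statistically and sterically over loss of the single hindered C1–H, so the isopropenyl isomer should dominate and no stereocentre is touched.

Step 3
Reactants: 4 (2R,5S)-2-methyl-5-(prop-1-en-2-yl)-2-vinyltetrahydrofuran
Product: 5 (2R,5S)-5-acetyl-2-methyltetrahydrofuran-2-carbaldehyde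
Conditions: O3, CH2Cl2, −78 °C; then Me2S, −78 °C to rt
Reagents that add atoms: ozone, [O-][O+]=O
Why: Ozonolysis with reductive work-up cleaves both terminal alkenes at once to the C5 aldehyde and the C10 methyl ketone, and the cold neutral conditions should leave the epimerisable C1 untouched.

Step 4
Reactants: 6 3,4-dibromofuran
Product: 9 (4-bromofuran-3-yl)methanol, via furyllithium 7 (not isolated), via bromofuraldehyde 8 (not isolated)
Conditions: n-BuLi (1.0 equiv), Et2O, −78 °C; DMF, −78 °C; then MeOH, NaBH4, −78 to 0 °C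
Reagents that add atoms: N,N-dimethylformamide, CN(C)C=O
Why: Bromine–lithium exchange on the symmetrical dibromide gives one monolithio species that is configurationally safe at −78 °C, and formylation followed by borohydride reduction in the same flask installs C13.

Step 5
Reactants: 9 (4-bromofuran-3-yl)methanol
Product: 10 [(4-bromofuran-3-yl)methoxy](tert-butyl)dimethylsilane
Conditions: TBSCl, imidazole, CH2Cl2, rt
Reagents that add atoms: tert-butyldimethylsilyl chloride, CC(C)(C)[Si](C)(C)Cl
Why: Standard silylation of a primary alcohol masks O13 against the organometallic steps that follow.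

Step 6
Reactants: 10 [(4-bromofuran-3-yl)methoxy](tert-butyl)dimethylsilane; 5 (2R,5S)-5-acetyl-2-methyltetrahydrofuran-2-carbaldehyde
Product: 13 furyl carbinol 1-[(2S,5R)-5-{(R)-[3-bromo-4-(tert-butyldimethylsilyloxymethyl)furan-2-yl](hydroxy)methyl}-5-methyltetrahydrofuran-2-yl]ethanone, via lithiofuran 11 (not isolated), via furyltitanium 12 (not isolated)
Conditions: 10, LiN(iPr)2, THF, −78 °C; ClTi(OiPr)3, −78 to −40 °C; then 5, −78 to −20 °C; aqueous work-up
Reagents that add atoms: none
Why: Deprotonation occurs at the furan C–H next to bromine (future C6), and the aryltitanium triisopropoxide is a mild carbonyl-addition reagent that should take the aldehyde and spare the methyl ketone; as a non-chelating nucleophile it should follow the polar Felkin–Anh model to (5R), a centre that is erased in step 16.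

Step 7
Reactants: 13 furyl carbinol
Product: 14 bromoacetate of 13 at O5
Conditions: BrCH2COBr, pyridine, CH2Cl2, 0 °C
Reagents that add atoms: bromoacetyl bromide, O=C(Br)CBr
Why: O-acylation of the only hydroxyl group brings in C8 and C9 without touching any stereocentre.

Step 8
Reactants: 14 bromoacetate
Product: 16 eight-membered hydroxy lactone (1S,4R,5R,10R) in which O5–C8(=O)–C9H2–C10(OH)(CH3) bridges C5 and C1 of the tetrahydrofuran, via samarium enolate 15 (not isolated)
Conditions: SmI2 (2.2 equiv), THF, −78 °C, slow addition of 14 (final 0.005 M); aqueous work-up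
Reagents that add atoms: none
Why: In this intramolecular samarium Reformatsky reaction SmI2 reduces only the α-bromo ester, and in the trivalent samarium enolate 15 the metal should also bind the ketone oxygen and the ring oxygen, so that the short tether from C5 can deliver C9 to one ketone face only, which closes the eight-membered lactone and should set C10 as (R).

Step 9
Reactants: 16 eight-membered hydroxy lactone
Product: 17 O10-triethylsilyl ether of 16
Conditions: TESOTf, 2,6-lutidine, CH2Cl2, 0 °C
Reagents that add atoms: triethylsilyl triflate, CC[Si](CC)(CC)OS(=O)(=O)C(F)(F)F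
Why: Silylation with the reactive triflate covers the tertiary alcohol, so that step 10 meets neither an acidic proton nor a β-alkoxide that could undergo retro-aldol cleavage.

Step 10
Reactants: 17 silyl-protected bromofuryl lactone
Product: 20 furan-fused nine-membered ketone (1S,4R,5R,10R) bearing C8=O on furan carbon C7 plus a free C5–OH, via aryllithium 18 (not isolated), via tetrahedral alkoxide 19 (not isolated)
Conditions: n-BuLi (1.05 equiv), THF/Et2O, −100 to −78 °C; then pH 7 aqueous quench
Reagents that add atoms: none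
Why: Bromine–lithium exchange at C7 should outrun addition of n-BuLi to the lactone at −100 °C and gives aryllithium 18, whose carbanion is linked to the acyl carbon through C7–C6–C5–O5–C8. It adds to the lactone carbonyl in a 5-exo-trig closure to give the tetrahedral alkoxide 19, which collapses by expelling the C5 alkoxide, so that O5 leaves the ring and C6 and C7 enter it: the eight-membered ring O–C4–C5–O5–C8–C9–C10–C1 becomes the nine-membered ring O–C4–C5–C6–C7–C8–C9–C10–C1. The closest known reaction types are the Parham cyclization, the anionic homo-Fries (1,4 oxygen-to-carbon acyl) rearrangement of ortho-lithiated benzylic esters and the ring-enlarging nucleophilic acyl substitution of halo lactones. No stereocentre is created in 20, and C1, C4, C5 and C10 are not touched. The step needs exchange to win over carbonyl attack by n-BuLi and over proton transfer from C9, which the low temperature, the five-membered transition state and the silyl ether on O10 should secure. The conversion of an aryllithium and an ester into a ketone and an alkoxide makes the ring enlargement irreversible.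

Step 11
Reactants: 20 furan-fused nine-membered ketone
Product: 21 triol ketone (free O5–H, O10–H and O13–H)
Conditions: HF·pyridine, pyridine, THF, 0 °C to rt
Reagents that add atoms: none
Why: Buffered fluoride desilylation removes both silyl groups without the basic conditions that could trigger retro-aldol cleavage of the C8/C10 β-hydroxy ketone.

Step 12
Reactants: 21 triol ketone
Product: 22 5,13-diacetate
Conditions: Ac2O (2.5 equiv), pyridine, DMAP (cat.), CH2Cl2, 0 °C
Reagents that add atoms: acetic anhydride, CC(=O)OC(C)=O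
Why: Selective acetylation takes the primary O13 (the acetate of the target) and the secondary O5 (the later leaving group), while the tertiary O10–H is too hindered to react at 0 °C.

Step 13
Reactants: 22 5,13-diacetate
Product: 23 C12 pinacol boronate of 22
Conditions: [Ir(OMe)(cod)]2 (3 mol%), 4,4′-di-tert-butyl-2,2′-bipyridine (6 mol%), B2pin2, methyl tert-butyl ether, 50 °C
Reagents that add atoms: bis(pinacolato)diboron, CC1(C)OB(OC1(C)C)B1OC(C)(C)C(C)(C)O1
Why: Iridium-catalysed C–H borylation prefers the α-C–H of furans, and C12–H is the only ring C–H left, so one regioisomer should form while ketone and esters are tolerated.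

Step 14
Reactants: 23 C12 pinacol boronate
Product: 24 (8S)-alcohol, the 8,10-syn diol
Conditions: Et2BOMe, THF/MeOH 4:1, −78 °C; NaBH4, −78 °C; then repeated evaporation from MeOH
Reagents that add atoms: none
Why: In the Narasaka–Prasad reduction Et2BOMe ties O10 and the C8 ketone into a six-membered boron chelate and external hydride adds axially, which should give the 1,3-syn diol, that is (8S) next to (10R), with acetates and boronate left intact by the peroxide-free work-up.

Step 15
Reactants: 24 (8S)-alcohol
Product: 25 8-O-methacrylate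
Conditions: methacrylic anhydride, Et3N, DMAP (cat.), CH2Cl2, 0 °C to rt
Reagents that add atoms: methacrylic anhydride, C=C(C)C(=O)OC(=O)C(C)=C
Why: DMAP-catalysed acylation takes the secondary O8–H with retention at C8 and leaves the tertiary O10–H free.

Step 16
Reactants: 25 8-O-methacrylate
Product: 27 target CNP0516045.1, via hydroxyfuran 26 (not isolated)
Conditions: 30% H2O2, pH 7 phosphate buffer, THF, 0 °C; then Et3N, CH2Cl2, 0 °C
Reagents that add atoms: hydrogen peroxide, OO
Why: Oxidation of the furyl boronate gives 2-hydroxyfuran 26, whose oxygen pushes through C12=C11 and C7=C6 to expel the C5 acetate (vinylogous E1cB 1,6-elimination, dearomatization of the furan), which creates the lactone carbonyl, C7=C11 and C5=C6 at once, and the nine-membered ring should allow only the geometry with C4 and C7 cis (5E).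

Compound list
1 | (R)-(−)-linalool, (3R)-3,7-dimethylocta-1,6-dien-3-ol | C=C[C@](C)(O)CCC=C(C)C | starting material
2 | (3R,6R)-6,7-epoxylinalool | C=C[C@](C)(O)CC[C@H]1OC1(C)C | intermediate
3 | cis-linalool oxide, 2-[(2S,5R)-5-methyl-5-vinyltetrahydrofuran-2-yl]propan-2-ol | CC(C)(O)[C@@H]1CC[C@](C)(C=C)O1 | intermediate
4 | (2R,5S)-2-methyl-5-(prop-1-en-2-yl)-2-vinyltetrahydrofuran | C=C(C)[C@@H]1CC[C@](C)(C=C)O1 | intermediate
5 | (2R,5S)-5-acetyl-2-methyltetrahydrofuran-2-carbaldehyde | CC(=O)[C@@H]1CC[C@](C)(C=O)O1 | intermediate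
6 | 3,4-dibromofuran | Brc1cocc1Br | starting material
7 | 4-bromo-3-furyllithium | [Li]c1cocc1Br | intermediate
8 | 4-bromofuran-3-carbaldehyde | O=Cc1cocc1Br | intermediate
9 | (4-bromofuran-3-yl)methanol | OCc1cocc1Br | intermediate
10 | [(4-bromofuran-3-yl)methoxy](tert-butyl)dimethylsilane | CC(C)(C)[Si](C)(C)OCc1cocc1Br | intermediate
11 | 3-bromo-4-(tert-butyldimethylsilyloxymethyl)-2-furyllithium | [Li]c1occ(CO[Si](C)(C)C(C)(C)C)c1Br | intermediate
12 | [3-bromo-4-(tert-butyldimethylsilyloxymethyl)furan-2-yl]titanium triisopropoxide | CC(C)O[Ti](OC(C)C)(OC(C)C)c1occ(CO[Si](C)(C)C(C)(C)C)c1Br | intermediate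
13 | furyl carbinol (1S,4R,5R): 2-acetyl-5-methyltetrahydrofuran carrying CH(OH)(3-bromo-4-TBSOCH2-furan-2-yl) on C4 | CC(=O)[C@@H]1CC[C@](C)([C@@H](O)c2occ(CO[Si](C)(C)C(C)(C)C)c2Br)O1 | intermediate
14 | O5-bromoacetate of 13 | CC(=O)[C@@H]1CC[C@](C)([C@@H](OC(=O)CBr)c2occ(CO[Si](C)(C)C(C)(C)C)c2Br)O1 | intermediate
15 | diiodosamarium ester enolate of 14 | CC(=O)[C@@H]1CC[C@](C)([C@@H](OC(=C)O[Sm](I)I)c2occ(CO[Si](C)(C)C(C)(C)C)c2Br)O1 | intermediate
16 | eight-membered β-hydroxy lactone (1S,4R,5R,10R), bromofuryl group on C5 | O=C1C[C@@](C)(O)[C@@H]2CC[C@](C)([C@@H](O1)c3occ(CO[Si](C)(C)C(C)(C)C)c3Br)O2 | intermediate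
17 | O10-triethylsilyl ether of 16 | O=C1C[C@@](C)(O[Si](CC)(CC)CC)[C@@H]2CC[C@](C)([C@@H](O1)c3occ(CO[Si](C)(C)C(C)(C)C)c3Br)O2 | intermediate
18 | C7-lithiated lactone | O=C1C[C@@](C)(O[Si](CC)(CC)CC)[C@@H]2CC[C@](C)([C@@H](O1)c3occ(CO[Si](C)(C)C(C)(C)C)c3[Li])O2 | intermediate
19 | tetrahedral lithium alkoxide (C8 bound to OLi, O5, C7 and C9) | [Li]OC12C[C@@](C)(O[Si](CC)(CC)CC)[C@@H]3CC[C@](C)([C@@H](O1)c4occ(CO[Si](C)(C)C(C)(C)C)c42)O3 | intermediate
20 | furan-fused nine-membered ketone (1S,4R,5R,10R), C5–OH free, O10-TES, O13-TBS | O=C1C[C@@](C)(O[Si](CC)(CC)CC)[C@@H]2CC[C@](C)([C@@H](O)c3occ(CO[Si](C)(C)C(C)(C)C)c31)O2 | intermediate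
21 | triol ketone (1S,4R,5R,10R) | O=C1C[C@@](C)(O)[C@@H]2CC[C@](C)([C@@H](O)c3occ(CO)c31)O2 | intermediate
22 | 5,13-diacetate of 21 | O=C1C[C@@](C)(O)[C@@H]2CC[C@](C)([C@@H](OC(C)=O)c3occ(COC(C)=O)c31)O2 | intermediate
23 | C12 pinacol boronate of 22 | O=C1C[C@@](C)(O)[C@@H]2CC[C@](C)([C@@H](OC(C)=O)c3oc(B4OC(C)(C)C(C)(C)O4)c(COC(C)=O)c31)O2 | intermediate
24 | (1S,4R,5R,8S,10R)-8,10-diol boronate | O[C@H]1C[C@@](C)(O)[C@@H]2CC[C@](C)([C@@H](OC(C)=O)c3oc(B4OC(C)(C)C(C)(C)O4)c(COC(C)=O)c31)O2 | intermediate
25 | 8-O-methacrylate of 24 | C=C(C)C(=O)O[C@H]1C[C@@](C)(O)[C@@H]2CC[C@](C)([C@@H](OC(C)=O)c3oc(B4OC(C)(C)C(C)(C)O4)c(COC(C)=O)c31)O2 | intermediate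
26 | C12-hydroxyfuran from 25 | C=C(C)C(=O)O[C@H]1C[C@@](C)(O)[C@@H]2CC[C@](C)([C@@H](OC(C)=O)c3oc(O)c(COC(C)=O)c31)O2 | intermediate
27 | CNP0516045.1, (1S,4R,5E,8S,10R) | C=C(C)C(=O)O[C@H]1C[C@@](C)(O)[C@@H]2CC[C@](C)(/C=C3/OC(=O)C(COC(C)=O)=C31)O2 | target

Total step count: 16. Longest linear sequence: 14 steps (steps 1–3 and 6–16).

Steps most likely to fail

Step 10. The aryllithium may be quenched by proton transfer from C9, followed by loss of the β-silyloxy group. Alternatively n-BuLi may attack the lactone, or the tetrahedral adduct may not open.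
- The fallback sets out from 17. Aminolysis with MeNH(OMe)·HCl and i-PrMgCl opens the lactone to the hydroxy Weinreb amide F1.
- TESCl and imidazole give the bis-triethylsilyl ether F2.
- Bromine–lithium exchange with t-BuLi at −78 °C then lets C7 attack the non-enolised, chelating amide in a direct Parham-type closure to the nine-membered ketone F3.
- HF·pyridine brings F3 back to the route at 21.

Step 8. The enolate may be protonated before the medium ring closes, or facial selectivity at the ketone may be poor if the samarium chelate does not form.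
- The fallback sets out from 13. TESCl and imidazole give the silyl ether F4.
- A BF3·OEt2-promoted Mukaiyama aldol addition of 1-methoxy-1-(trimethylsilyloxy)ethene follows. Its open transition state under the polar Felkin–Anh model also leads to (10R) and gives the β-hydroxy methyl ester F5.
- LiOH and then AcOH/THF/H2O give the seco acid F6.
- Shiina macrolactonization (2-methyl-6-nitrobenzoic anhydride, DMAP, slow addition) at the secondary O5–H returns to the route at 16.

Step 13. Borylation may be slow next to the C11 substituent, or the ketone may be reduced by the borane that is formed.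
- The fallback sets out from 22. Electrophilic bromination with N-bromosuccinimide in THF at 0 °C, at the only free furan position, gives the C12 bromide F7.
- Miyaura borylation (Pd(dppf)Cl2, B2pin2, KOAc, dioxane, 80 °C) returns to the route at 23.

Further compounds
F1 | step 10 | hydroxy Weinreb amide from ring opening of 17 | CON(C)C(=O)C[C@@](C)(O[Si](CC)(CC)CC)[C@@H]1CC[C@](C)([C@@H](O)c2occ(CO[Si](C)(C)C(C)(C)C)c2Br)O1
F2 | step 10 | O5,O10-bis(triethylsilyl) Weinreb amide | CON(C)C(=O)C[C@@](C)(O[Si](CC)(CC)CC)[C@@H]1CC[C@](C)([C@@H](O[Si](CC)(CC)CC)c2occ(CO[Si](C)(C)C(C)(C)C)c2Br)O1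
F3 | step 10 | fully silylated nine-membered ketone | O=C1C[C@@](C)(O[Si](CC)(CC)CC)[C@@H]2CC[C@](C)([C@@H](O[Si](CC)(CC)CC)c3occ(CO[Si](C)(C)C(C)(C)C)c31)O2
F4 | step 8 | O5-triethylsilyl ether of 13 | CC(=O)[C@@H]1CC[C@](C)([C@@H](O[Si](CC)(CC)CC)c2occ(CO[Si](C)(C)C(C)(C)C)c2Br)O1
F5 | step 8 | (10R)-β-hydroxy methyl ester | COC(=O)C[C@@](C)(O)[C@@H]1CC[C@](C)([C@@H](O[Si](CC)(CC)CC)c2occ(CO[Si](C)(C)C(C)(C)C)c2Br)O1
F6 | step 8 | seco acid with free O5–H and O10–H | OC(=O)C[C@@](C)(O)[C@@H]1CC[C@](C)([C@@H](O)c2occ(CO[Si](C)(C)C(C)(C)C)c2Br)O1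
F7 | step 13 | C12 bromide of 22 | O=C1C[C@@](C)(O)[C@@H]2CC[C@](C)([C@@H](OC(C)=O)c3oc(Br)c(COC(C)=O)c31)O2
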